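The hour is a poor unit for substrate here, so I count in half-lives. Each flask receives substrate at a steady rate while reagent already stands in it, and I first ask which given numbers the count can feel.

| flask | substrate | reagent | remark | time |
|---|---|---|---|---|
| cedar | 0.30 M (fed, over 4.0 h) | 0.23 M | run made earlier |  |
| larch | 0.30 M (fed, over 4.0 h) | 1.2 M | run made earlier |  |
| north-west | 0.30 M (fed, over 4.0 h) | 0.300 M |  | 25 h |
| south | 0.30 M (fed, over 4.0 h) | 0.500 M |  | 25 h |
| north | 0.30 M (fed, over 4.0 h) | 0.800 M |  | 25 h |
| east | 0.30 M (fed, over 4.0 h) | 1.00 M |  | 25 h |
| south-west | 0.30 M (fed, over 4.0 h) | 1.50 M |  | 25 h |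

cedar run (percent of the substrate charged)

| time / h | target / % | substrate / % |
|---|---|---|
| 2.00 | 4 | 44 |
| 6.00 | 3 | 43 |
| 12.0 | 14 | 15 |
| 20.0 | 20 | 2 |

larch run (percent of the substrate charged)

| time / h | target / % | substrate / % |
|---|---|---|
| 2.00 | 0 | 41 |
| 6.00 | 5 | 46 |
| 12.0 | 14 | 12 |
| 20.0 | 23 | 5 |

- the earlier runs were read with a standard deviation of 2 percentage points
- "hardly changes" means that all values lie within two and a half points (for a concentration: within two and a half percent of the largest)
- percentages count the whole charge, also what has not yet gone in

1. amount of target at the end, in percent of the substrate charged for north-west, south, north, east, south-west, in this order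
2. the course of these numbers from the first flask to the last (rises, then falls / hardly changes / falls, then rises / rises all the way / falls all the way)

The charge of substrate is 0.30 M in each flask, so the flasks do not differ in it. Reagent changes by a factor of 5.22 between the cedar and larch runs, but substrate at 12.0 h reads 15% in cedar and 12% in larch. That gap of 3 percentage points stands against a scatter of 2 points, so I take substrate loss as first-order and free of reagent.

The feed can be replaced by its midpoint, which gives the count of half-lives up to the asked time:

N = (t − tf/2) / half-life

That replacement reaches 2.00 h to either end of the feed, and I weigh this once a half-life stands beside it.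

The half-life is the second number to weigh. Both readings used for it lie after the feed, and taken apart they give 3.95 h for cedar and 3.10 h for larch. The residue at 25 h then lies between 0.579% and 1.76%, a spread of a factor of 3.05. A shift of the midpoint by 2.00 h is a factor of 1.57 with the larch half-life, the shorter one, so the half-life weighs more than the midpoint. Any value in that range is a small residue, so pooling the two runs is good enough.

Pooled, the substrate half-life, the time in which first-order loss halves what stands, is:

3.49 h

N = 6.60

residue = 1.03%

So I commit to about 1.03% of substrate at 25 h. For target the count gives no figure: at 20.0 h cedar holds 78.0% of its charge in neither column and larch 72.0%, and I take target to come out of that unseen stock.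

The forecast reads 27%, 27%, 27%, 27% and 27%, a course that hardly changes, on the ground that “reagent is never limiting”.

The flasks give 27.3%, 32.2%, 32.2%, 30.8% and 26.6%, and the course is: rises, then falls.

    substrate → intermediate A (k = 5.31 × 10⁻⁵ s⁻¹)
    substrate ⇌ dormant form (K = 1.79, k = 2.03 × 10⁻⁶ s⁻¹)
    reagent + intermediate A → target (k = 8.19 × 10⁻⁵ M⁻¹ s⁻¹)
    reagent + intermediate B → intermediate C (k = 2.34 × 10⁻⁵ M⁻¹ s⁻¹)
    intermediate C ⇌ intermediate D (K = 0.190, k = 5.10 × 10⁻⁶ s⁻¹)
    reagent + intermediate A ⇌ intermediate B (K = 7.71 M⁻¹, k = 0.00105 M⁻¹ s⁻¹)
    intermediate D → side product (k = 4.97 × 10⁻⁶ s⁻¹)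

North-west ends at 27.3% of target with 34.5% as intermediate A, and its substrate stands at 1.1%, where 6.60 half-lives of 3.49 h gave me 1.03%. South has the same count behind it and shows the same substrate, 1.1% at 25.0 h. Target in south is 32.2%, and intermediate A in south stands at 16.9%.

Readings and results were generated by integration on assumed constants; noise was put on by code.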